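Time first: the south run is this very flask, followed to 80.0 min, and the questions go on to 4.0 h.

| flask | E | X | remark | time |
|---|---|---|---|---|
| south | 0.10 M | 49 mM (held) | the very flask that is asked about, followed so far |  |
| flask | 0.10 M | 49 mM (held) |  | 4.0 h |

south run (percent of the E charged)

| time / min | L / % | Q / % | E / % |
|---|---|---|---|
| 6.00 | 22.2 | 45.7 | 1.3 |
| 12.0 | 32.2 | 55.3 | 0 |
| 30.0 | 40.7 | 58.8 | 0 |
| 80.0 | 39.2 | 58.5 | 0 |

(standard deviation of a reading: 1 percentage point)

- share of L in L plus Q at 80 s
- share of L in L plus Q at 15 min
- share of L in L plus Q at 4.0 h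
- which of L and Q there is more of at 4.0 h

- the analysis behind the earlier runs scatters by 1 percentage point, standard deviation
- at the start none of X is in solution

We read the ratio of L to Q in two ways. One way divides the two readings. The other uses Q and E and books the whole remainder of the charge as L. At 6.00 min they part, 0.486 against 1.16, since 31 percentage points of the charge reads as none of the three. The balance way cheats there, because Q later gains 13 points by 30.0 min, so the remainder was not all L. At 30.0 min the ways meet, 0.692 and 0.701.

So we trust the late readings. Pooling the readings at 30.0 min and 80.0 min gives the end selectivity, our selectivity factor: the ratio of L to Q once each holds steady within the scatter, read here as S = 0.681. Its logarithm is −0.167. One point on L moves that by 0.0111, so Q's lead is 15.0 such steps wide. Taking S on to 4.0 h, we expect a share of L of 40.5%. At 12.0 min the ways still give 0.582 and 0.808, so 15 min stays a bracket for us. We give no number for 80 s, which lies before the first reading.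

The forecast says 23% (12% to 33%) at 80 s, 38.8% (37% to 40.5%) at 15 min, and 40.3% (37.5% to 42%) at 4.0 h, with Q ahead. Its late ground: “The plateau shows no significant drift”.

The flask gives 39.2%, 38.5% and 40.1%, with Q ahead. The forecast parts from it at 80 s, by 16 points.

    E + Z → J (k = 0.650 L mol⁻¹ s⁻¹)
    Z + J → Q (k = 0.240 L mol⁻¹ s⁻¹)
    E → D (k = 0.00930 s⁻¹)
    D → L (k = 0.00320 s⁻¹)
    X ⇌ Z, rate k5*(csat - [Z]) (kL = 0.0310 s⁻¹)
    E ⇌ G (K = 2.30, k = 0.00990 s⁻¹)

At 4.0 h this flask's ratio is 0.669, logarithm −0.175, and the 0.00800 between that and the −0.167 we read for S lies inside our step of 0.0111. The neighbour flask is charged with cE = 0.25 M, all else held. Its share of L is 46.2%, so its ratio is 0.857, logarithm −0.0668. That is 0.108 up, on a charge up by 0.398 in logarithm. At 4.00 h the neighbour holds L 46.2% and Q 53.8%.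

(The numbers in the tables were computed with constants of no real substance, noise included.)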